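The cyclopentane C1–C5 (daucane numbering: C1 quaternary methyl carbon, C2 angelate carbinol, C3 methylene, C4 isopropyl carbinol, C5 ring-fusion CH, C6 aroyloxy carbon, C7–C10 the rest of the cycloheptene) carries oxygen on C2 and C4 flanking the C3 methylene, a latent β-hydroxy ketone. The route closes this ring onto a preformed cycloheptene: a lithium enolate formed at the only enolisable position of a C2 methyl ketone (C1 is quaternary) adds to a C4 isopropyl ketone held trans to it, creating the C3–C4 bond and the C4 carbinol in one operation. The 1,4-diketone precursor arises from a dianionic Ireland–Claisen rearrangement, ring-closing metathesis and Wacker oxidation.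

Key step: step 9

Assumption: ethyl 2-[(2R)-oxiran-2-yl]acetate, pent-1-en-4-yne, angelic acid and 4-[(tert-butyldimethylsilyl)oxy]benzoic acid are taken as catalogue chemicals.

Convention: β is the face of the C1 methyl group; TBS = tert-butyldimethylsilyl, TMS = trimethylsilyl.

Step 1
Reactants: 1 ethyl 2-[(2R)-oxiran-2-yl]acetate
Product: 2 ethyl (3S)-3-hydroxy-5-methylhex-5-enoate
Conditions: isopropenylmagnesium bromide (1.3 equiv), CuI (10 mol%), THF, −40 °C; dilute HCl
Reagents that add atoms: isopropenylmagnesium bromide CC(=C)[Mg]Br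
Why: Copper-catalysed Grignard opening of the terminal epoxide at its CH2 carbon (SN2) should outrun attack on the ester at −40 °C and leaves the purchased carbinol centre (the later C6) untouched.

Step 2
Reactants: 3 pent-1-en-4-yne
Product: 5 (2E)-3-methylhexa-2,5-dien-1-ol, via alkenylalane 4 (not isolated)
Conditions: Me3Al (2 equiv), Cp2ZrCl2 (20 mol%), CH2Cl2, 0 → 23 °C; then (CH2O)n, THF, 0 → 23 °C; dilute HCl
Reagents that add atoms: trimethylaluminium C[Al](C)C; paraformaldehyde (formaldehyde unit) C=O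
Why: Negishi zirconium-catalysed carboalumination adds CH3 and Al syn across the terminal alkyne only, so trapping the alkenylalane with formaldehyde should give the (E)-allylic alcohol with allyl trans to CH2OH.

Step 3
Reactants: 2 ethyl (3S)-3-hydroxy-5-methylhex-5-enoate; 5 (2E)-3-methylhexa-2,5-dien-1-ol
Product: 6 (2E)-3-methylhexa-2,5-dien-1-yl (3S)-3-hydroxy-5-methylhex-5-enoate
Conditions: 5 (1.5 equiv), Ti(OEt)4 (10 mol%), toluene, 100 °C, EtOH distilled off
Reagents that add atoms: none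
Why: Titanate-mediated transesterification is neutral, so the β-hydroxy ester should exchange its alkoxy group without dehydration or loss of configuration.

Step 4
Reactants: 6 (2E)-3-methylhexa-2,5-dien-1-yl (3S)-3-hydroxy-5-methylhex-5-enoate
Product: 8 (2S,3S)-3-hydroxy-5-methyl-2-[(3S)-3-methylhexa-1,5-dien-3-yl]hex-5-enoic acid, via dilithium dianion 7 (not isolated)
Conditions: LiN(iPr)2 (LDA, 2.3 equiv), THF, −78 → 23 °C (to 50 °C if slow); dilute HCl
Reagents that add atoms: none
Why: Dianionic Ireland–Claisen (ester-enolate Claisen) rearrangement: the lithium alkoxide–enolate chelate fixes the enolate geometry (C6 cis to OLi) and shields one face, so the allyl unit should bond to C5 anti to the C6 side chain (Frater–Seebach sense) through a chair in which the (E)-alkene places allyl equatorial and methyl axial, setting C5 and quaternary C1 from the C6 carbinol in one event.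

Step 5
Reactants: 8 (2S,3S)-3-hydroxy-5-methyl-2-[(3S)-3-methylhexa-1,5-dien-3-yl]hex-5-enoic acid
Product: 10 (2S,3S)-3-[(tert-butyldimethylsilyl)oxy]-5-methyl-2-[(3S)-3-methylhexa-1,5-dien-3-yl]hex-5-enoic acid, via bis-silyl compound 9 (not isolated)
Conditions: TBSOTf (2.4 equiv), 2,6-lutidine (4 equiv), CH2Cl2, −78 → 0 °C; then AcOH/THF/H2O, 23 °C
Reagents that add atoms: tert-butyldimethylsilyl triflate CC(C)(C)[Si](C)(C)OS(=O)(=O)C(F)(F)F
Why: Silylation covers both hydroxyl and carboxyl, and the far more labile silyl ester should be hydrolysed selectively by mild aqueous acid, leaving the secondary silyl ether.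

Step 6
Reactants: 10 (2S,3S)-3-[(tert-butyldimethylsilyl)oxy]-5-methyl-2-[(3S)-3-methylhexa-1,5-dien-3-yl]hex-5-enoic acid
Product: 12 (4S,5S)-5-[(tert-butyldimethylsilyl)oxy]-2,7-dimethyl-4-[(3S)-3-methylhexa-1,5-dien-3-yl]oct-7-en-3-one, via acid chloride 11 (not isolated)
Conditions: 1-chloro-N,N,2-trimethylprop-1-en-1-amine (Ghosez reagent, 1.2 equiv), CH2Cl2, 0 → 23 °C; then iPrMgCl (1.3 equiv), CuI (10 mol%), THF, −78 °C
Reagents that add atoms: isopropylmagnesium chloride CC(C)[Mg]Cl
Why: Neutral acid chloride formation followed by copper-catalysed acylation of the Grignard reagent should stop at the ketone, and the weakly basic organocopper at −78 °C should not epimerise C5.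

Step 7
Reactants: 12 (4S,5S)-5-[(tert-butyldimethylsilyl)oxy]-2,7-dimethyl-4-[(3S)-3-methylhexa-1,5-dien-3-yl]oct-7-en-3-one
Product: 13 1-[(1S,2S,7S)-2-[(tert-butyldimethylsilyl)oxy]-7-ethenyl-4,7-dimethylcyclohept-4-en-1-yl]-2-methylpropan-1-one
Conditions: second-generation Grubbs catalyst (5 mol%), CH2Cl2 (0.005 M), 40 °C
Reagents that add atoms: none
Why: Ring-closing metathesis should initiate at the unhindered allyl alkene and close onto the methallyl alkene to give the trisubstituted cycloheptene, while the vinyl group on quaternary C1 is too hindered to load the catalyst and could only form a cyclobutene with the allyl carbene.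

Step 8
Reactants: 13 1-[(1S,2S,7S)-2-[(tert-butyldimethylsilyl)oxy]-7-ethenyl-4,7-dimethylcyclohept-4-en-1-yl]-2-methylpropan-1-one
Product: 14 1-[(1S,2S,7R)-7-acetyl-2-[(tert-butyldimethylsilyl)oxy]-4,7-dimethylcyclohept-4-en-1-yl]-2-methylpropan-1-one
Conditions: PdCl2 (20 mol%), CuCl (1 equiv), O2 (1 atm), DMF/H2O 7:1, 23 °C
Reagents that add atoms: water O
Why: Tsuji–Wacker oxidation with divalent palladium should convert the monosubstituted vinyl group into the methyl ketone by Markovnikov hydroxypalladation (the classical γ,δ-enone to 1,4-diketone case), the trisubstituted ring alkene being inert.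

Step 9
Reactants: 14 1-[(1S,2S,7R)-7-acetyl-2-[(tert-butyldimethylsilyl)oxy]-4,7-dimethylcyclohept-4-en-1-yl]-2-methylpropan-1-one
Product: 16 (3R,3aS,4S,8aR)-4-[(tert-butyldimethylsilyl)oxy]-3-hydroxy-6,8a-dimethyl-3-(propan-2-yl)-3,3a,4,5,8,8a-hexahydroazulen-1(2H)-one, via lithium enolate 15 (not isolated)
Conditions: LiN(iPr)2 (LDA, 1.1 equiv), THF, −78 → −40 °C; AcOH in THF, −78 °C
Reagents that add atoms: none
Why: LDA should remove a proton from the acetyl CH3, the only kinetically accessible α-position (C1 is quaternary; the isobutyryl α-hydrogens at C5 and on the isopropyl group are tertiary and shielded), and the lithium enolate then adds through C3 to the C4 carbonyl in an intramolecular aldol addition, the closest known type being the aldol stage of the Tsuji 1,4-diketone cyclopentannulation stopped before dehydration. The cyclopentane closes in the 5-(enolexo)-exo-trig mode onto the trans-disposed acyl groups, giving the trans-fused hydroazulene without touching C1 or C5. C4 is the only new stereocentre and is controlled by C5: with the C5–H bond eclipsing the isopropyl group to minimise allylic 1,3-strain, the enolate tethered at C1 reaches only the carbonyl face that leaves isopropyl anti to C6 and its silyloxy group, so the hydroxyl should end cis to C6 and to the C1 methyl; this is also the more stable epimer should the lithium aldolate equilibrate by retro-aldol. The step needs site-selective enolisation and survival of the β-hydroxy ketone; the quaternary C1, the low temperature and a cold acetic acid quench of the chelated lithium aldolate should secure both and prevent dehydration to the cyclopentenone or silyl migration from O6.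

Step 10
Reactants: 16 (3R,3aS,4S,8aR)-4-[(tert-butyldimethylsilyl)oxy]-3-hydroxy-6,8a-dimethyl-3-(propan-2-yl)-3,3a,4,5,8,8a-hexahydroazulen-1(2H)-one
Product: 17 (1R,3R,3aS,4S,8aR)-4-[(tert-butyldimethylsilyl)oxy]-6,8a-dimethyl-3-(propan-2-yl)-1,2,3,3a,4,5,8,8a-octahydroazulene-1,3-diol
Conditions: NaBH4 (2 equiv), MeOH/THF, −20 → 0 °C
Reagents that add atoms: none
Why: Substrate-controlled borohydride reduction: as with 17-oxo steroids, hydride should approach the C2 carbonyl from the α face, anti to the pseudo-axial C1 methyl and the C4 hydroxyl, giving the C2 alcohol cis to both (methanol suppresses hydroxyl-directed delivery).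

Step 11
Reactants: 17 (1R,3R,3aS,4S,8aR)-4-[(tert-butyldimethylsilyl)oxy]-6,8a-dimethyl-3-(propan-2-yl)-1,2,3,3a,4,5,8,8a-octahydroazulene-1,3-diol; 18 angelic acid [(2Z)-2-methylbut-2-enoic acid]
Product: 20 (1R,3R,3aS,4S,8aR)-4-[(tert-butyldimethylsilyl)oxy]-3-hydroxy-6,8a-dimethyl-3-(propan-2-yl)-1,2,3,3a,4,5,8,8a-octahydroazulen-1-yl (2Z)-2-methylbut-2-enoate, via mixed anhydride 19 (not isolated)
Conditions: 18 (3 equiv), 2,4,6-trichlorobenzoyl chloride (3 equiv), Et3N (3 equiv), toluene, 23 °C; then 17, toluene, 80 °C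
Reagents that add atoms: none
Why: Yamaguchi-type mixed-anhydride acylation without a nucleophilic catalyst should transfer the angeloyl group to the secondary C2 hydroxyl without Z to E isomerisation, the tertiary C4 hydroxyl being too hindered to react.

Step 12
Reactants: 20 (1R,3R,3aS,4S,8aR)-4-[(tert-butyldimethylsilyl)oxy]-3-hydroxy-6,8a-dimethyl-3-(propan-2-yl)-1,2,3,3a,4,5,8,8a-octahydroazulen-1-yl (2Z)-2-methylbut-2-enoate
Product: 21 (1R,3R,3aS,4S,8aR)-3,4-dihydroxy-6,8a-dimethyl-3-(propan-2-yl)-1,2,3,3a,4,5,8,8a-octahydroazulen-1-yl (2Z)-2-methylbut-2-enoate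
Conditions: HF·pyridine, THF/pyridine, 0 → 23 °C
Reagents that add atoms: none
Why: Fluoride-mediated desilylation under buffered acidic conditions should free the C6 hydroxyl without acyl migration or cleavage of the angelate.

Step 13
Reactants: 21 (1R,3R,3aS,4S,8aR)-3,4-dihydroxy-6,8a-dimethyl-3-(propan-2-yl)-1,2,3,3a,4,5,8,8a-octahydroazulen-1-yl (2Z)-2-methylbut-2-enoate; 22 4-[(tert-butyldimethylsilyl)oxy]benzoic acid
Product: 23 (1R,3R,3aS,4S,8aR)-3-hydroxy-6,8a-dimethyl-1-{[(2Z)-2-methylbut-2-enoyl]oxy}-3-(propan-2-yl)-1,2,3,3a,4,5,8,8a-octahydroazulen-4-yl 4-[(tert-butyldimethylsilyl)oxy]benzoate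
Conditions: 22 (2 equiv), DCC (2 equiv), DMAP (0.3 equiv), CH2Cl2, 23 °C
Reagents that add atoms: none
Why: Steglich esterification should acylate the only secondary hydroxyl (C6), the tertiary C4 hydroxyl staying free as in the natural 6-esters of this skeleton.

Step 14
Reactants: 23 (1R,3R,3aS,4S,8aR)-3-hydroxy-6,8a-dimethyl-1-{[(2Z)-2-methylbut-2-enoyl]oxy}-3-(propan-2-yl)-1,2,3,3a,4,5,8,8a-octahydroazulen-4-yl 4-[(tert-butyldimethylsilyl)oxy]benzoate
Product: 24 (1R,3R,3aS,4S,8aR)-3-hydroxy-6,8a-dimethyl-1-{[(2Z)-2-methylbut-2-enoyl]oxy}-3-(propan-2-yl)-1,2,3,3a,4,5,8,8a-octahydroazulen-4-yl 4-hydroxybenzoate (CNP0188626.1)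
Conditions: KHF2 (2 equiv), MeOH, 23 °C
Reagents that add atoms: none
Why: Bifluoride cleaves aryl silyl ethers selectively at room temperature, so the phenol should be released with both esters and the tertiary alcohol untouched.

Compound list
1 | ethyl 2-[(2R)-oxiran-2-yl]acetate | CCOC(=O)C[C@@H]1CO1 | starting material
2 | ethyl (3S)-3-hydroxy-5-methylhex-5-enoate | CCOC(=O)C[C@@H](O)CC(C)=C | intermediate
3 | pent-1-en-4-yne | C=CCC#C | starting material
4 | dimethyl[(1E)-2-methylpenta-1,4-dien-1-yl]alane | C=CC/C(C)=C/[Al](C)C | intermediate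
5 | (2E)-3-methylhexa-2,5-dien-1-ol | C=CC/C(C)=C/CO | intermediate
6 | (2E)-3-methylhexa-2,5-dien-1-yl (3S)-3-hydroxy-5-methylhex-5-enoate | C=CC/C(C)=C/COC(=O)C[C@@H](O)CC(C)=C | intermediate
7 | dilithium alkoxide–enolate of 6 (enolate oxygen cis to the carbinol carbon) | [Li+].[Li+].C=CC/C(C)=C/CO/C([O-])=C/[C@@H]([O-])CC(C)=C | intermediate
8 | (2S,3S)-3-hydroxy-5-methyl-2-[(3S)-3-methylhexa-1,5-dien-3-yl]hex-5-enoic acid | OC(=O)[C@H]([C@@H](O)CC(C)=C)[C@@](C)(CC=C)C=C | intermediate
9 | tert-butyldimethylsilyl (2S,3S)-3-[(tert-butyldimethylsilyl)oxy]-5-methyl-2-[(3S)-3-methylhexa-1,5-dien-3-yl]hex-5-enoate | CC(C)(C)[Si](C)(C)OC(=O)[C@H]([C@@H](O[Si](C)(C)C(C)(C)C)CC(C)=C)[C@@](C)(CC=C)C=C | intermediate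
10 | (2S,3S)-3-[(tert-butyldimethylsilyl)oxy]-5-methyl-2-[(3S)-3-methylhexa-1,5-dien-3-yl]hex-5-enoic acid | OC(=O)[C@H]([C@@H](O[Si](C)(C)C(C)(C)C)CC(C)=C)[C@@](C)(CC=C)C=C | intermediate
11 | (2S,3S)-3-[(tert-butyldimethylsilyl)oxy]-5-methyl-2-[(3S)-3-methylhexa-1,5-dien-3-yl]hex-5-enoyl chloride | ClC(=O)[C@H]([C@@H](O[Si](C)(C)C(C)(C)C)CC(C)=C)[C@@](C)(CC=C)C=C | intermediate
12 | (4S,5S)-5-[(tert-butyldimethylsilyl)oxy]-2,7-dimethyl-4-[(3S)-3-methylhexa-1,5-dien-3-yl]oct-7-en-3-one | CC(C)C(=O)[C@H]([C@@H](O[Si](C)(C)C(C)(C)C)CC(C)=C)[C@@](C)(CC=C)C=C | intermediate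
13 | 1-[(1S,2S,7S)-2-[(tert-butyldimethylsilyl)oxy]-7-ethenyl-4,7-dimethylcyclohept-4-en-1-yl]-2-methylpropan-1-one | CC(C)C(=O)[C@@H]1[C@@H](O[Si](C)(C)C(C)(C)C)CC(C)=CC[C@@]1(C)C=C | intermediate
14 | 1-[(1S,2S,7R)-7-acetyl-2-[(tert-butyldimethylsilyl)oxy]-4,7-dimethylcyclohept-4-en-1-yl]-2-methylpropan-1-one | CC(C)C(=O)[C@@H]1[C@@H](O[Si](C)(C)C(C)(C)C)CC(C)=CC[C@@]1(C)C(C)=O | intermediate
15 | lithium enolate of the acetyl group of 14 | [Li+].CC(C)C(=O)[C@@H]1[C@@H](O[Si](C)(C)C(C)(C)C)CC(C)=CC[C@@]1(C)C([O-])=C | intermediate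
16 | (3R,3aS,4S,8aR)-4-[(tert-butyldimethylsilyl)oxy]-3-hydroxy-6,8a-dimethyl-3-(propan-2-yl)-3,3a,4,5,8,8a-hexahydroazulen-1(2H)-one | O=C1C[C@@](O)(C(C)C)[C@@H]2[C@@H](O[Si](C)(C)C(C)(C)C)CC(C)=CC[C@]21C | intermediate
17 | (1R,3R,3aS,4S,8aR)-4-[(tert-butyldimethylsilyl)oxy]-6,8a-dimethyl-3-(propan-2-yl)-1,2,3,3a,4,5,8,8a-octahydroazulene-1,3-diol | O[C@@H]1C[C@@](O)(C(C)C)[C@@H]2[C@@H](O[Si](C)(C)C(C)(C)C)CC(C)=CC[C@]21C | intermediate
18 | angelic acid, (2Z)-2-methylbut-2-enoic acid | C/C=C(/C)C(=O)O | starting material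
19 | (2Z)-2-methylbut-2-enoic 2,4,6-trichlorobenzoic anhydride | C/C=C(/C)C(=O)OC(=O)c1c(Cl)cc(Cl)cc1Cl | intermediate
20 | (1R,3R,3aS,4S,8aR)-4-[(tert-butyldimethylsilyl)oxy]-3-hydroxy-6,8a-dimethyl-3-(propan-2-yl)-1,2,3,3a,4,5,8,8a-octahydroazulen-1-yl (2Z)-2-methylbut-2-enoate | C/C=C(/C)C(=O)O[C@@H]1C[C@@](O)(C(C)C)[C@@H]2[C@@H](O[Si](C)(C)C(C)(C)C)CC(C)=CC[C@]21C | intermediate
21 | (1R,3R,3aS,4S,8aR)-3,4-dihydroxy-6,8a-dimethyl-3-(propan-2-yl)-1,2,3,3a,4,5,8,8a-octahydroazulen-1-yl (2Z)-2-methylbut-2-enoate | C/C=C(/C)C(=O)O[C@@H]1C[C@@](O)(C(C)C)[C@@H]2[C@@H](O)CC(C)=CC[C@]21C | intermediate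
22 | 4-[(tert-butyldimethylsilyl)oxy]benzoic acid | CC(C)(C)[Si](C)(C)Oc1ccc(cc1)C(=O)O | starting material
23 | (1R,3R,3aS,4S,8aR)-3-hydroxy-6,8a-dimethyl-1-{[(2Z)-2-methylbut-2-enoyl]oxy}-3-(propan-2-yl)-1,2,3,3a,4,5,8,8a-octahydroazulen-4-yl 4-[(tert-butyldimethylsilyl)oxy]benzoate | C/C=C(/C)C(=O)O[C@@H]1C[C@@](O)(C(C)C)[C@@H]2[C@@H](OC(=O)c3ccc(O[Si](C)(C)C(C)(C)C)cc3)CC(C)=CC[C@]21C | intermediate
24 | (1R,3R,3aS,4S,8aR)-3-hydroxy-6,8a-dimethyl-1-{[(2Z)-2-methylbut-2-enoyl]oxy}-3-(propan-2-yl)-1,2,3,3a,4,5,8,8a-octahydroazulen-4-yl 4-hydroxybenzoate | C/C=C(/C)C(=O)O[C@@H]1C[C@@](O)(C(C)C)[C@@H]2[C@@H](OC(=O)c3ccc(O)cc3)CC(C)=CC[C@]21C | target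

Total step count: 14. Longest linear sequence: 13 steps (1 to 24 through steps 1 and 3–14; step 2 supplies alcohol 5).

Steps most likely to fail

Step 4 (dianionic Ireland–Claisen). The rearrangement may proceed with too little face discrimination at the chelated enolate or partly through a boat, eroding control at C5 and C1, or stall at the hindered alkene terminus. The fallback replaces chelate control by a protected silyl ketene acetal rearrangement and sets out from 6. The carbinol is silylated (TBSCl, imidazole, DMF) to (2E)-3-methylhexa-2,5-dien-1-yl (3S)-3-[(tert-butyldimethylsilyl)oxy]-5-methylhex-5-enoate F1. Enolisation with LDA in THF/DMPU in the presence of TMSCl at −78 °C should give the (Z)-trimethylsilyl ketene acetal F2 (the same enolate geometry as in the chelate). On warming to 23–60 °C this should rearrange through the chair to the trimethylsilyl ester of the rearranged acid F3, and aqueous work-up hydrolyses the silyl ester. The fallback comes back to the route at 10, so step 5 is not needed.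

Step 9 (key aldol). The lithium aldolate may revert by retro-aldol, dehydrate to the cyclopentenone, or undergo proton transfer to the isobutyryl side with loss of the silyloxy group. The fallback generates the enolate reductively and irreversibly and sets out from 14. Kinetic trapping (LDA with TMSCl present, THF, −78 °C) gives the trimethylsilyl enol ether of the acetyl group F4. NBS in THF at −78 °C converts it into the bromomethyl ketone 1-[(1S,2S,7R)-7-(bromoacetyl)-2-[(tert-butyldimethylsilyl)oxy]-4,7-dimethylcyclohept-4-en-1-yl]-2-methylpropan-1-one F5. SmI2 in THF at −78 °C then effects an intramolecular samarium Reformatsky cyclisation under neutral, chelating conditions, and the fallback comes back to the route at 16.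

Step 10 (ketone reduction). Hydroxyl-directed hydride delivery to the β face, or too little steric bias, may give the C2 epimer. The fallback masks the directing group and uses a bulky hydride, setting out from 16. N-(trimethylsilyl)imidazole silylates the tertiary hydroxyl to give the C4 trimethylsilyl ether of the ketone F6. LiBH(sBu)3 (L-Selectride) in THF at −78 °C should then attack only from the open α face to give the C2 alcohol with the C4 trimethylsilyl ether F7. K2CO3 in MeOH removes the trimethylsilyl group, and the fallback comes back to the route at 17.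

Further compounds
F1 | step 4 | (2E)-3-methylhexa-2,5-dien-1-yl (3S)-3-[(tert-butyldimethylsilyl)oxy]-5-methylhex-5-enoate | C=CC/C(C)=C/COC(=O)C[C@@H](O[Si](C)(C)C(C)(C)C)CC(C)=C
F2 | step 4 | (Z)-trimethylsilyl ketene acetal of F1 | C=CC/C(C)=C/CO/C(O[Si](C)(C)C)=C/[C@@H](O[Si](C)(C)C(C)(C)C)CC(C)=C
F3 | step 4 | trimethylsilyl (2S,3S)-3-[(tert-butyldimethylsilyl)oxy]-5-methyl-2-[(3S)-3-methylhexa-1,5-dien-3-yl]hex-5-enoate | C[Si](C)(C)OC(=O)[C@H]([C@@H](O[Si](C)(C)C(C)(C)C)CC(C)=C)[C@@](C)(CC=C)C=C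
F4 | step 9 | 1-[(1S,2S,7R)-2-[(tert-butyldimethylsilyl)oxy]-4,7-dimethyl-7-{1-[(trimethylsilyl)oxy]ethenyl}cyclohept-4-en-1-yl]-2-methylpropan-1-one | CC(C)C(=O)[C@@H]1[C@@H](O[Si](C)(C)C(C)(C)C)CC(C)=CC[C@@]1(C)C(O[Si](C)(C)C)=C
F5 | step 9 | 1-[(1S,2S,7R)-7-(bromoacetyl)-2-[(tert-butyldimethylsilyl)oxy]-4,7-dimethylcyclohept-4-en-1-yl]-2-methylpropan-1-one | CC(C)C(=O)[C@@H]1[C@@H](O[Si](C)(C)C(C)(C)C)CC(C)=CC[C@@]1(C)C(=O)CBr
F6 | step 10 | (3R,3aS,4S,8aR)-4-[(tert-butyldimethylsilyl)oxy]-6,8a-dimethyl-3-(propan-2-yl)-3-[(trimethylsilyl)oxy]-3,3a,4,5,8,8a-hexahydroazulen-1(2H)-one | O=C1C[C@@](O[Si](C)(C)C)(C(C)C)[C@@H]2[C@@H](O[Si](C)(C)C(C)(C)C)CC(C)=CC[C@]21C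
F7 | step 10 | (1R,3R,3aS,4S,8aR)-4-[(tert-butyldimethylsilyl)oxy]-6,8a-dimethyl-3-(propan-2-yl)-3-[(trimethylsilyl)oxy]-1,2,3,3a,4,5,8,8a-octahydroazulen-1-ol | O[C@@H]1C[C@@](O[Si](C)(C)C)(C(C)C)[C@@H]2[C@@H](O[Si](C)(C)C(C)(C)C)CC(C)=CC[C@]21C
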